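If you want what stands in a flask at a late time, first count how many half-lives of Z fit into that time. Z goes to X with dissolved G, or turns into J, which gives L with G; G comes from E.

the same everywhere: E 200 mM (held)

| charge | Z | J | remark | time |
|---|---|---|---|---|
| Tuesday's | 1.5 M | 0.30 M | run made earlier |  |
| Saturday's | 3 M | 0.45 M | run made earlier |  |
| flask | 3.0 M | 0.300 M |  | 15 d |

| run | time / d | L / % | X / % | Z / % |
|---|---|---|---|---|
| Tuesday's | 0.625 | 45.0 | 10.1 | 39.5 |
| Tuesday's | 1.25 | 65.0 | 16.8 | 17.0 |
| Tuesday's | 2.50 | 78.0 | 19.0 | 3.4 |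
| Tuesday's | 5.00 | 79.5 | 19.6 | 0 |
| Tuesday's | 10.0 | 78.7 | 20.3 | 0 |
| Saturday's | 0.625 | 44.3 | 10.6 | 41.9 |
| Saturday's | 1.25 | 63.8 | 16.6 | 18.7 |
| Saturday's | 2.50 | 77.3 | 19.1 | 3.3 |
| Saturday's | 5.00 | 79.8 | 20.1 | 0.2 |
| Saturday's | 10.0 | 79.8 | 20.4 | 0.2 |

(readings scatter by 0.5 percentage points)

* ratio of L to X at 30 min
* ratio of L to X at 15 d

Does Z last until the end? Tuesday's readings give a half-life of 0.514 d, and Saturday's Z percentages, at twice the Z, run close beside them. I carry this over to the new flask, where 15 d holds 29.2 half-lives. Tuesday's Z already reads 0% at 5.00 d.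

So how does the charge divide? Take the end split, the L made per X made, which your last readings put at 3.89, a selectivity. The runs had J at 0.200 and 0.150 of Z, and I take the same split for the new flask at 0.100, which leaves X 20.4% of the charge.

What about 30 min? That is only 0.0405 of a half-life, so the end split need not hold yet. The first readings, at 0.625 d, give 4.46 and 4.18; with a scatter of 0.5 percentage points on an X of about 10.1%, that gap is too small to show a trend with the J charged. They also stand later than 30 min, so I take their mean, 4.32, as a rough figure only.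

The forecast says 5.5 and 3.8, holding that “J/Z stays near the charged 0.10”.

The new flask gives 4.17 and 3.84.

    Z ⇌ J (K = 0.140, k = 0.130 h⁻¹)
    Z + G → X (k = 0.0670 M⁻¹ h⁻¹)
    G + J → L (k = 2.70 M⁻¹ h⁻¹)
    E ⇌ G, rate k4*(csat - [G]) (kL = 5.30 h⁻¹)

In the new flask at 0.518 d, the path to L uses G 3.8 times as fast as the path to X, close to the end split of 3.89, and Z and J relax with a half-life of 0.655 h, shorter than the 0.059 d of J by the path to L. At 15.0 d X stands at 20.7% and L at 79.3%.

Now charge 0.51 M of J, 0.170 equiv: the end split of 3.89 gives X 20.4% of the charge, and the computed flask ends at 3.92 with X at 20.3%.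

(The readings are calculated for substances that don't exist; scatter was added.)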